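## The problem

The target 21 is an open-chain lignan: a butane-1,4-diol dibenzoate (C9–C8–C8'–C9') whose two inner carbons each carry a benzyl group, C7 with ring A (3-hydroxy-4-methoxyphenyl) on C8 and C7' with ring B (4-hydroxy-3-methoxyphenyl) on C8'. No ring holds the backbone, so the chain has to be built bond by bond. The only stereocentres, C8 and C8' (both R), sit side by side on a flexible chain and carry near-identical CH2 substituents. Neither can be expected to direct the other by simple acyclic induction, so each must be set by a catalyst, a chiral reagent or a stereospecific transfer. The two halves differ only in which phenol oxygen is methylated, so the molecule is almost but not quite C2-symmetric, and rings A and B must enter as separate, unambiguous pieces. The fragile groups are the two primary benzoates (lost to hydride, organometallics and hydroxide), the two free phenols on electron-rich rings (oxidants, electrophiles) and the underlying 1,4-diol, which cyclodehydrates to a tetrahydrofuran in acid. The esters must therefore come late and the phenol protection must leave without touching them. The feature that opens the key step is that C8 is a methine whose three carbon neighbours are C7 (CH2–aryl), C9 (CH2–O) and C8'. Read as ring A–C7H2–C8H(B)–C9H2(Si), this is an aryl electrophile, the two carbons of a vinylboron unit and a one-carbon nucleophile, with boron left on C8 exactly where the bond to C8' is needed.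

## Retrosynthesis

**21 to 19.** The two phenolic O–benzyl bonds of dibenzoate 20 and then the two ester C–O bonds are cut, leading to diol 19. Benzyl is chosen over silyl or acetal protection because it survives organolithium reagents, alkaline peroxide and fluoride, and leaves by hydrogenolysis, which does not touch benzoates. The forward steps ask only for exhaustive acylation of two primary alcohols and a clean hydrogenolysis.

**19 to 15.** The C9–O bond is traced to the C–Si bond of silane 18, and the C9'–O bond to the primary C–B bond of boronate 17. Boronate 17 loses C9' (the C8'–C9' bond) to give the secondary boronate 15. Both carbinol carbons thus enter at the alcohol oxidation level from nucleophilic one-carbon reagents, and no carboxyl reduction is needed. Silicon and boron are unmasked under different conditions, so neither oxidation disturbs the other. The forward reactions are 1,2-shifts that retain configuration at the migrating carbon.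

**15 to 9 and 12.** The central C8–C8' bond is cut. This is the most convergent cut and separates the ring A half (boronate 9) from the ring B half (ester 12). Each half then derives from a different commercial phenol, which settles the unsymmetrical aryl pattern. Cutting C7'–C8' instead would require benzylation of an existing stereocentre with no handle for control. The forward reaction must create C8' under reagent control and transfer C8 with retention. A sparteine-lithiated α-oxyalkyl carbenoid does both. The hindered 2,4,6-triisopropylbenzoate is preferred to a carbamate as leaving group because the boron partner is a secondary, doubly β-branched boronic ester.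

**9 to 4, 6 and 7.** The ring A–C7 and C8–C9 bonds are cut together, passing through borate 8. The neighbouring option, cutting C7–C8 (benzyl nucleophile on an α-halo boronate), needs a stoichiometric chiral director and a benzylic Grignard reagent. The chosen cut is catalytic, sets C8, and reduces boronate 9 to an aryl triflate 4, vinylboronic ester 7 and silylmethyllithium 6. The forward reaction must favour the three-component pathway over direct cross-coupling and must discriminate the faces of an unsubstituted vinyl group.

**Building blocks.** Triflate 4 comes from phenol 3, and 3 from aldehyde 1 by aryl migration to oxygen through formate 2. Organolithium 6 comes from chloride 5 and lithium. Ester 12 comes from alcohol 11, the benzyl ether of homovanillyl alcohol 10. All are one or two standard operations from commercial materials.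

## Roads not taken

**Alternative 1:** The cut is at C7'–C8' and C7–C8 on a five-membered template in which C9 is a lactone carbonyl and C9' an acetal carbon.
- Forward step: lithiated 2-[4-(benzyloxy)-3-methoxyphenyl]-1,3-dithiane A2 adds to C8' of (5R)-5-(menthyloxy)furan-2(5H)-one A1, anti to the menthyloxy group. The lactone enolate is then alkylated at C8 with 3-(benzyloxy)-4-methoxybenzyl bromide A3, anti to the new substituent, giving the trans,trans lactone A4.
- Merits: two C–C bonds and both stereocentres form in one flask. The acetal centre relays to C8' and C8' to C8 through a ring, which is the relay the open chain lacks. The auxiliary is cheap and the tactic is well established for lignans of this type.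
- Weak points: C9 and C9' arrive at the wrong oxidation level, so a hydride reduction that also expels the auxiliary is needed. The dithiane must be removed with a nickel reagent in the presence of two aryl benzyl ethers. The auxiliary is stoichiometric.
- Comparison: the step count is about the same (roughly eleven), and the stereochemical outcome is more certain than in the chosen plan, because it rests on ring-controlled diastereoselection and not on a catalyst meeting a new substrate pair. The chosen plan offers catalytic induction at C8, independent reagent control at C8', carbinol carbons that need no redox adjustment, and no sulfur.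

**Alternative 2:** The cut is at C8–C8' and C7–C8, with C8 supplied by a dichloromethane-derived carbenoid.
- Forward step: the carbenoid adds to boron of (4S,5S)-4,5-dicyclohexyl-2-{(2S)-1-[4-(benzyloxy)-3-methoxyphenyl]-3-[dimethyl(phenyl)silyl]propan-2-yl}-1,3,2-dioxaborolane A5, and C8' migrates to carbon under control of the C2-symmetric diol. [3-(Benzyloxy)-4-methoxybenzyl]magnesium chloride A6 then displaces the remaining chloride by a second migration to give boronate A7, with boron on C8 for the C9 insertion.
- Merits: diol-directed migration is among the most dependable stereoselective C–C bond formations. It needs no transition metal and leads into the same end game as the chosen plan.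
- Weak points: A5 already contains C8', which needs a first cycle of the same kind. The chain is therefore grown linearly on one boron atom with a stoichiometric chiral diol. Each cycle pairs a cryogenic carbenoid step with an electron-rich benzylic Grignard reagent (prone to Wurtz coupling) attacking a hindered α-chloro boronate, where chloride exchange can erode configuration. The route is one or two steps longer.
- Comparison: stereocontrol is at least as secure as in the chosen plan. The chosen plan offers convergence (three pieces joined in one catalytic step, the two aryl halves in the next), catalytic control of C8 and fewer organometallic operations on advanced material. This logic is kept as the fallback for C8'.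

**Alternative 3:** The cut is at C8–C9 and C8'–C9' at once, leaving (E)-1-[3-(benzyloxy)-4-methoxyphenyl]-4-[4-(benzyloxy)-3-methoxyphenyl]but-2-ene A8.
- Forward step: a chiral divalent palladium catalyst with an oxidant adds two methoxycarbonyl groups syn across the alkene to give succinate A9 with both stereocentres. Hydride reduction, benzoylation and hydrogenolysis would finish the synthesis.
- Merits: this is by far the shortest road. Both stereocentres come from one catalytic step, and the relative configuration follows from syn addition to an (E)-alkene.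
- Weak points: enantioselective double alkoxycarbonylation is established for terminal and aryl-conjugated alkenes, not for unactivated 1,2-dialkyl alkenes. A8 has allylic, benzylic hydrogens on both sides, so palladium hydride isomerisation into conjugation competes. The two alkene ends differ only in remote OMe and OBn positions, which gives the catalyst little to distinguish. A8 itself is hard to make pure, because cross-metathesis of two nearly identical allylarenes gives a statistical mixture.
- Comparison: in step economy this road is clearly better (perhaps seven steps against eleven). The chosen plan offers C–C bond formations of reaction types already shown on closely related substrates, and an aryl pattern fixed by separate building blocks.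

Key step: step 4

Assumption: aldehyde 1 is bought; it is also one benzylation away from isovanillin.

Assumption: the (Rp,Rp) antipode of the ferrocenyl ligand in step 4 is taken to be the one that gives (S)-9. If the sense is the reverse, the (Sp,Sp) antipode is used and nothing else changes.

## Route

Step 1
Reactants: 1 3-(benzyloxy)-4-methoxybenzaldehyde
Product: 3 3-(benzyloxy)-4-methoxyphenol, via aryl formate 2 (not isolated)
Conditions: mCPBA, CH2Cl2, rt; aq. NaHCO3 wash; then K2CO3 (cat.), MeOH, rt
Reagents that add atoms: 3-chloroperoxybenzoic acid (mCPBA), O=C(OO)c1cccc(Cl)c1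
Why: Baeyer–Villiger oxidation of an electron-rich benzaldehyde (Dakin-type): the p-methoxyaryl group migrates to oxygen in the peracid adduct to give formate 2, which mild methanolysis cleaves to the phenol. The benzyl and methyl ethers are inert.

Step 2
Reactants: 3 3-(benzyloxy)-4-methoxyphenol
Product: 4 3-(benzyloxy)-4-methoxyphenyl trifluoromethanesulfonate
Conditions: Tf2O, pyridine, CH2Cl2, 0 °C
Reagents that add atoms: trifluoromethanesulfonic anhydride, O=S(=O)(OS(=O)(=O)C(F)(F)F)C(F)(F)F
Why: O-sulfonylation of a phenol; no other nucleophilic site is present.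

Step 3
Reactants: 5 (chloromethyl)dimethyl(phenyl)silane
Product: 6 [dimethyl(phenyl)silyl]methyllithium
Conditions: Li dispersion (1% Na), pentane, reflux; filter from LiCl under Ar; titrate
Reagents that add atoms: lithium, [Li]
Why: Reductive lithiation of a primary alkyl chloride by lithium metal, as for the trimethylsilyl analogue. In a hydrocarbon LiCl precipitates, so the filtered solution is halide-free, which step 4 requires.

Step 4
Reactants: 7 2-ethenyl-4,4,5,5-tetramethyl-1,3,2-dioxaborolane (vinylboronic acid pinacol ester); 6 [dimethyl(phenyl)silyl]methyllithium; 4 3-(benzyloxy)-4-methoxyphenyl trifluoromethanesulfonate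
Product: 9 2-{(2S)-1-[3-(benzyloxy)-4-methoxyphenyl]-3-[dimethyl(phenyl)silyl]propan-2-yl}-4,4,5,5-tetramethyl-1,3,2-dioxaborolane, via lithium vinylboron ate complex 8 (not isolated)
Conditions: 7, 6, Et2O, 0 °C to rt; evaporate; then 4, Pd(OAc)2 (2 mol%), (Rp,Rp)-2,2'-bis[(S)-α-(dimethylamino)benzyl]-1,1'-bis(diphenylphosphino)ferrocene (Mandyphos ligand, 2.4 mol%), THF, 60 °C
Reagents that add atoms: none
Why: This is the known enantioselective palladium-catalysed conjunctive cross-coupling of a vinylboron ate complex with an aryl triflate, used unchanged. Organolithium 6 adds to boron of 7 to give the four-coordinate borate 8; oxidative addition of triflate 4 to the zerovalent palladium–bisphosphine complex gives a cationic aryl–divalent palladium species which, having only a non-coordinating triflate counter-ion, binds the vinyl group of 8. The silylmethyl group then shifts from boron to the α-carbon (C8–C9 bond) anti to palladium while palladium bonds to the terminal carbon (C7), and reductive elimination forms the ring A–C7 bond and returns zerovalent palladium. No ring closes. The one new stereocentre, C8, is set in the metallate shift by the chiral ferrocenyl bisphosphine, which decides the alkene face that palladium occupies. The step needs the conjunctive pathway to beat direct Suzuki–Miyaura transfer of the vinyl or silylmethyl group and β-hydride elimination from the alkylpalladium intermediate; the triflate electrophile, the halide-free solution of 6 and the wide-bite-angle ligand, which speeds reductive elimination, secure this. The unsubstituted vinyl group leaves no regiochemical choice, the silylmethyl group is the only carbon group on boron that can migrate, and the ethers and the C–Si bond are spectators.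

Step 5
Reactants: 10 4-(2-hydroxyethyl)-2-methoxyphenol (homovanillyl alcohol)
Product: 11 2-[4-(benzyloxy)-3-methoxyphenyl]ethanol
Conditions: BnBr, K2CO3, acetone, reflux
Reagents that add atoms: benzyl bromide, BrCc1ccccc1
Why: Williamson ether synthesis; with carbonate only the phenol is deprotonated, so the primary alcohol is not alkylated.

Step 6
Reactants: 11 2-[4-(benzyloxy)-3-methoxyphenyl]ethanol
Product: 12 2-[4-(benzyloxy)-3-methoxyphenyl]ethyl 2,4,6-tri(propan-2-yl)benzoate
Conditions: 2,4,6-triisopropylbenzoic acid, PPh3, DIAD, THF, 0 °C to rt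
Reagents that add atoms: 2,4,6-tri(propan-2-yl)benzoic acid, CC(C)c1cc(C(C)C)c(C(=O)O)c(C(C)C)c1
Why: Mitsunobu esterification of a primary alcohol. The hindered benzoate resists carbonyl attack by s-BuLi, directs α-lithiation and later serves as the leaving group.

Step 7
Reactants: 12 2-[4-(benzyloxy)-3-methoxyphenyl]ethyl 2,4,6-tri(propan-2-yl)benzoate; 9 2-{(2S)-1-[3-(benzyloxy)-4-methoxyphenyl]-3-[dimethyl(phenyl)silyl]propan-2-yl}-4,4,5,5-tetramethyl-1,3,2-dioxaborolane
Product: 15 2-{(2R,3R)-1-[4-(benzyloxy)-3-methoxyphenyl]-3-[3-(benzyloxy)-4-methoxybenzyl]-4-[dimethyl(phenyl)silyl]butan-2-yl}-4,4,5,5-tetramethyl-1,3,2-dioxaborolane, via lithiated benzoate 13 (not isolated), via boron ate complex 14 (not isolated)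
Conditions: 12, s-BuLi, (−)-sparteine, Et2O, −78 °C, 5 h; then 9, −78 °C; then warm to reflux (35 °C)
Reagents that add atoms: none
Why: Sparteine-mediated lithiation–borylation: s-BuLi/(−)-sparteine removes the pro-S hydrogen α to oxygen to give the configurationally stable (S)-carbenoid 13, which boronate 9 traps with retention to give 14. On warming, C8 migrates from boron to carbon anti to the leaving benzoate, with retention at C8 and inversion at the carbenoid carbon. C8' (R) is thus set by the diamine alone and C8 is carried over unchanged.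

Step 8
Reactants: 15 2-{(2R,3R)-1-[4-(benzyloxy)-3-methoxyphenyl]-3-[3-(benzyloxy)-4-methoxybenzyl]-4-[dimethyl(phenyl)silyl]butan-2-yl}-4,4,5,5-tetramethyl-1,3,2-dioxaborolane
Product: 18 (2R,3R)-2-[4-(benzyloxy)-3-methoxybenzyl]-3-[3-(benzyloxy)-4-methoxybenzyl]-4-[dimethyl(phenyl)silyl]butan-1-ol, via chloromethyl ate complex 16 (not isolated), via homologated boronate 17 (not isolated)
Conditions: BrCH2Cl, n-BuLi, THF, −78 °C to rt; then 2 M NaOH, 30% H2O2, 0 °C to rt
Reagents that add atoms: bromochloromethane, ClCBr; hydrogen peroxide, OO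
Why: Matteson homologation: LiCH2Cl, formed in the presence of 15, adds to boron, and C8' migrates with retention to insert C9'. Alkaline peroxide then converts the primary C–B bond to C–OH by a carbon-to-oxygen shift, while the C–SiMe2Ph bond, which has no heteroatom on silicon, is untouched.

Step 9
Reactants: 18 (2R,3R)-2-[4-(benzyloxy)-3-methoxybenzyl]-3-[3-(benzyloxy)-4-methoxybenzyl]-4-[dimethyl(phenyl)silyl]butan-1-ol
Product: 19 (2R,3R)-2-[3-(benzyloxy)-4-methoxybenzyl]-3-[4-(benzyloxy)-3-methoxybenzyl]butane-1,4-diol
Conditions: KH, t-BuOOH, NMP, rt; then TBAF, 70 °C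
Reagents that add atoms: tert-butyl hydroperoxide, CC(C)(C)OO
Why: Fleming–Tamao oxidation in its basic peroxide variant for dimethylphenylsilyl groups: peroxide or alkoxide attack gives a pentacoordinate silicate, phenyl leaves as benzene, and C9 shifts from silicon to oxygen. No electrophile is present, so the electron-rich rings and benzyl ethers are safe, and the C9' alkoxide can assist through a six-membered siloxane.

Step 10
Reactants: 19 (2R,3R)-2-[3-(benzyloxy)-4-methoxybenzyl]-3-[4-(benzyloxy)-3-methoxybenzyl]butane-1,4-diol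
Product: 20 (2R,3R)-2-[3-(benzyloxy)-4-methoxybenzyl]-3-[4-(benzyloxy)-3-methoxybenzyl]butane-1,4-diyl dibenzoate
Conditions: BzCl, pyridine, DMAP (cat.), CH2Cl2, 0 °C to rt
Reagents that add atoms: benzoyl chloride, O=C(Cl)c1ccccc1
Why: DMAP-catalysed acylation of two unhindered primary alcohols. The non-acidic medium avoids cyclodehydration of the 1,4-diol.

Step 11
Reactants: 20 (2R,3R)-2-[3-(benzyloxy)-4-methoxybenzyl]-3-[4-(benzyloxy)-3-methoxybenzyl]butane-1,4-diyl dibenzoate
Product: 21 (2R,3R)-2-(3-hydroxy-4-methoxybenzyl)-3-(4-hydroxy-3-methoxybenzyl)butane-1,4-diyl dibenzoate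
Conditions: H2 (1 atm), 10% Pd/C, EtOAc/EtOH, rt
Reagents that add atoms: none
Why: Catalytic hydrogenolysis cleaves the two aryl benzyl ethers. Benzoate esters and the non-benzylic C–O bonds are stable, and no stereocentre is touched.

## Compound list

1 | 3-(benzyloxy)-4-methoxybenzaldehyde | COc1ccc(C=O)cc1OCc1ccccc1 | starting material
2 | 3-(benzyloxy)-4-methoxyphenyl formate | COc1ccc(OC=O)cc1OCc1ccccc1 | intermediate
3 | 3-(benzyloxy)-4-methoxyphenol | COc1ccc(O)cc1OCc1ccccc1 | intermediate
4 | 3-(benzyloxy)-4-methoxyphenyl trifluoromethanesulfonate | COc1ccc(OS(=O)(=O)C(F)(F)F)cc1OCc1ccccc1 | intermediate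
5 | (chloromethyl)dimethyl(phenyl)silane | ClC[Si](C)(C)c1ccccc1 | starting material
6 | [dimethyl(phenyl)silyl]methyllithium | [Li]C[Si](C)(C)c1ccccc1 | intermediate
7 | 2-ethenyl-4,4,5,5-tetramethyl-1,3,2-dioxaborolane | C=CB1OC(C)(C)C(C)(C)O1 | starting material
8 | lithium {[dimethyl(phenyl)silyl]methyl}(ethenyl)(2,3-dimethylbutane-2,3-diolato)borate | [Li+].C=C[B-]1(C[Si](C)(C)c2ccccc2)OC(C)(C)C(C)(C)O1 | intermediate
9 | 2-{(2S)-1-[3-(benzyloxy)-4-methoxyphenyl]-3-[dimethyl(phenyl)silyl]propan-2-yl}-4,4,5,5-tetramethyl-1,3,2-dioxaborolane | COc1ccc(C[C@@H](C[Si](C)(C)c2ccccc2)B2OC(C)(C)C(C)(C)O2)cc1OCc1ccccc1 | intermediate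
10 | 4-(2-hydroxyethyl)-2-methoxyphenol (homovanillyl alcohol) | COc1cc(CCO)ccc1O | starting material
11 | 2-[4-(benzyloxy)-3-methoxyphenyl]ethanol | COc1cc(CCO)ccc1OCc1ccccc1 | intermediate
12 | 2-[4-(benzyloxy)-3-methoxyphenyl]ethyl 2,4,6-tri(propan-2-yl)benzoate | COc1cc(CCOC(=O)c2c(C(C)C)cc(C(C)C)cc2C(C)C)ccc1OCc1ccccc1 | intermediate
13 | (1S)-2-[4-(benzyloxy)-3-methoxyphenyl]-1-lithioethyl 2,4,6-tri(propan-2-yl)benzoate (as its (−)-sparteine complex) | [Li][C@@H](Cc1ccc(OCc2ccccc2)c(OC)c1)OC(=O)c1c(C(C)C)cc(C(C)C)cc1C(C)C | intermediate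
14 | lithium [(1S)-2-[4-(benzyloxy)-3-methoxyphenyl]-1-{[2,4,6-tri(propan-2-yl)benzoyl]oxy}ethyl]{(2S)-1-[3-(benzyloxy)-4-methoxyphenyl]-3-[dimethyl(phenyl)silyl]propan-2-yl}(2,3-dimethylbutane-2,3-diolato)borate | [Li+].O=C(O[C@H](Cc1ccc(OCc2ccccc2)c(OC)c1)[B-]1(OC(C)(C)C(C)(C)O1)[C@H](C[Si](C)(C)c1ccccc1)Cc1ccc(OC)c(OCc2ccccc2)c1)c1c(C(C)C)cc(C(C)C)cc1C(C)C | intermediate
15 | 2-{(2R,3R)-1-[4-(benzyloxy)-3-methoxyphenyl]-3-[3-(benzyloxy)-4-methoxybenzyl]-4-[dimethyl(phenyl)silyl]butan-2-yl}-4,4,5,5-tetramethyl-1,3,2-dioxaborolane | COc1ccc(C[C@@H](C[Si](C)(C)c2ccccc2)[C@H](B2OC(C)(C)C(C)(C)O2)Cc2ccc(OCc3ccccc3)c(OC)c2)cc1OCc1ccccc1 | intermediate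
16 | lithium (chloromethyl){(2R,3R)-1-[4-(benzyloxy)-3-methoxyphenyl]-3-[3-(benzyloxy)-4-methoxybenzyl]-4-[dimethyl(phenyl)silyl]butan-2-yl}(2,3-dimethylbutane-2,3-diolato)borate | [Li+].ClC[B-]1(OC(C)(C)C(C)(C)O1)[C@H](Cc1ccc(OCc2ccccc2)c(OC)c1)[C@H](C[Si](C)(C)c1ccccc1)Cc1ccc(OC)c(OCc2ccccc2)c1 | intermediate
17 | 2-{(2R,3R)-2-[4-(benzyloxy)-3-methoxybenzyl]-3-[3-(benzyloxy)-4-methoxybenzyl]-4-[dimethyl(phenyl)silyl]butyl}-4,4,5,5-tetramethyl-1,3,2-dioxaborolane | COc1ccc(C[C@@H](C[Si](C)(C)c2ccccc2)[C@H](CB2OC(C)(C)C(C)(C)O2)Cc2ccc(OCc3ccccc3)c(OC)c2)cc1OCc1ccccc1 | intermediate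
18 | (2R,3R)-2-[4-(benzyloxy)-3-methoxybenzyl]-3-[3-(benzyloxy)-4-methoxybenzyl]-4-[dimethyl(phenyl)silyl]butan-1-ol | COc1ccc(C[C@@H](C[Si](C)(C)c2ccccc2)[C@H](CO)Cc2ccc(OCc3ccccc3)c(OC)c2)cc1OCc1ccccc1 | intermediate
19 | (2R,3R)-2-[3-(benzyloxy)-4-methoxybenzyl]-3-[4-(benzyloxy)-3-methoxybenzyl]butane-1,4-diol | COc1ccc(C[C@@H](CO)[C@H](CO)Cc2ccc(OCc3ccccc3)c(OC)c2)cc1OCc1ccccc1 | intermediate
20 | (2R,3R)-2-[3-(benzyloxy)-4-methoxybenzyl]-3-[4-(benzyloxy)-3-methoxybenzyl]butane-1,4-diyl dibenzoate | COc1ccc(C[C@@H](COC(=O)c2ccccc2)[C@H](COC(=O)c2ccccc2)Cc2ccc(OCc3ccccc3)c(OC)c2)cc1OCc1ccccc1 | intermediate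
21 | (2R,3R)-2-(3-hydroxy-4-methoxybenzyl)-3-(4-hydroxy-3-methoxybenzyl)butane-1,4-diyl dibenzoate | COc1ccc(C[C@@H](COC(=O)c2ccccc2)[C@H](COC(=O)c2ccccc2)Cc2ccc(O)c(OC)c2)cc1O | target

## Step count and risks

Total: 11 steps. Longest linear sequence: 8 steps (steps 1, 2, 4, 7, 8, 9, 10, 11).

**Step 4 (key step).** The most likely failures are direct transfer of the vinyl or silylmethyl group to the arylpalladium species (plain cross-coupling), β-hydride elimination after the metallate shift, and weak facial discrimination. The reasons are that the electron-rich triflate adds slowly to zerovalent palladium, the silylmethyl group is a less-tested migrating group than aryl or simple alkyl, and traces of halide block the alkene-binding site.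

Fallback, from 1 back to 9: Wittig methylenation of 1 (Ph3P=CH2) should give 2-(benzyloxy)-4-ethenyl-1-methoxybenzene F1. Cross-metathesis of F1 with allyl(dimethyl)phenylsilane under the second-generation Grubbs catalyst RuCl2(=CHPh)(PCy3)(H2IMes) should give {(2E)-3-[3-(benzyloxy)-4-methoxyphenyl]prop-2-en-1-yl}dimethyl(phenyl)silane F2. Enantioselective copper-catalysed protoboration of this β-substituted styrene (CuCl, NaOt-Bu, a chiral imidazolinium-derived N-heterocyclic carbene, B2pin2, MeOH, THF) places boron on the carbon remote from the arene and copper, then hydrogen, on the benzylic carbon. The route is rejoined at 9.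

**Step 7.** Deprotonation may stray from the carbon α to oxygen to the benzylic CH2 (followed by loss of the benzoate), to the aryl ring or to the benzyl ether. The 1,2-shift from the hindered secondary ate complex may also be slow enough for the complex to revert and lose configuration.

Fallback, from 9 back to 18, by diol-directed Matteson homologation:
- Boronate 9 is cleaved (NaIO4, NH4OAc, aqueous acetone) to {(2S)-1-[3-(benzyloxy)-4-methoxyphenyl]-3-[dimethyl(phenyl)silyl]propan-2-yl}boronic acid F3.
- F3 is esterified with (1S,2S)-1,2-dicyclohexylethane-1,2-diol (MgSO4, Et2O) to (4S,5S)-4,5-dicyclohexyl-2-{(2S)-1-[3-(benzyloxy)-4-methoxyphenyl]-3-[dimethyl(phenyl)silyl]propan-2-yl}-1,3,2-dioxaborolane F4.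
- LiCHCl2 (THF, −100 °C), then ZnCl2, should give (4S,5S)-2-{(1R,2S)-2-[3-(benzyloxy)-4-methoxybenzyl]-1-chloro-3-[dimethyl(phenyl)silyl]propyl}-4,5-dicyclohexyl-1,3,2-dioxaborolane F5.
- 1-(Benzyloxy)-4-(chloromethyl)-2-methoxybenzene F6 (from commercial 4-(benzyloxy)-3-methoxybenzyl alcohol and SOCl2) is converted with Mg into [4-(benzyloxy)-3-methoxybenzyl]magnesium chloride F7.
- F7 displaces the chloride of F5 with inversion to give (4S,5S)-2-{(2R,3R)-1-[4-(benzyloxy)-3-methoxyphenyl]-3-[3-(benzyloxy)-4-methoxybenzyl]-4-[dimethyl(phenyl)silyl]butan-2-yl}-4,5-dicyclohexyl-1,3,2-dioxaborolane F8.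
- LiCH2Cl then gives (4S,5S)-2-{(2R,3R)-2-[4-(benzyloxy)-3-methoxybenzyl]-3-[3-(benzyloxy)-4-methoxybenzyl]-4-[dimethyl(phenyl)silyl]butyl}-4,5-dicyclohexyl-1,3,2-dioxaborolane F9, and alkaline H2O2 returns the route at 18.

**Step 9.** Phenyl may be displaced from silicon only incompletely, or the C9–Si bond may be cleaved instead (protodesilylation), because the silane is a simple trialkyl(aryl)silane in a hot basic peroxide medium.

Fallback, from 18 back to 19: the dephenylation is made intramolecular and separated from the oxidation. t-BuOK in DMSO lets the C9' alkoxide attack silicon and expel benzene, giving (4R,5R)-4-[3-(benzyloxy)-4-methoxybenzyl]-5-[4-(benzyloxy)-3-methoxybenzyl]-2,2-dimethyl-1,2-oxasilinane F10. This alkoxysilane is then oxidised under standard Tamao conditions (H2O2, KF, KHCO3, THF/MeOH) to 19.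

**Step 3.** Wurtz-type coupling or attack of lithium on the arylsilane may lower the titre, and carried-over chloride would inhibit step 4.

Fallback, from 5 back to 9: chloride 5 and Mg in THF give {[dimethyl(phenyl)silyl]methyl}magnesium chloride F11. F11 adds to 7 to form chloromagnesium {[dimethyl(phenyl)silyl]methyl}(ethenyl)(2,3-dimethylbutane-2,3-diolato)borate F12. The conjunctive coupling with 4 is then run in the Grignard variant, with NaOTf as halide scavenger and the same Pd(OAc)2–ferrocenyl bisphosphine catalyst, returning the route at 9.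

## Further compounds

F1 | step 4 | 2-(benzyloxy)-4-ethenyl-1-methoxybenzene | COc1ccc(C=C)cc1OCc1ccccc1
F2 | step 4 | {(2E)-3-[3-(benzyloxy)-4-methoxyphenyl]prop-2-en-1-yl}dimethyl(phenyl)silane | COc1ccc(/C=C/C[Si](C)(C)c2ccccc2)cc1OCc1ccccc1
F3 | step 7 | {(2S)-1-[3-(benzyloxy)-4-methoxyphenyl]-3-[dimethyl(phenyl)silyl]propan-2-yl}boronic acid | COc1ccc(C[C@@H](C[Si](C)(C)c2ccccc2)B(O)O)cc1OCc1ccccc1
F4 | step 7 | (4S,5S)-4,5-dicyclohexyl-2-{(2S)-1-[3-(benzyloxy)-4-methoxyphenyl]-3-[dimethyl(phenyl)silyl]propan-2-yl}-1,3,2-dioxaborolane | COc1ccc(C[C@@H](C[Si](C)(C)c2ccccc2)B2O[C@@H](C3CCCCC3)[C@H](C3CCCCC3)O2)cc1OCc1ccccc1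
F5 | step 7 | (4S,5S)-2-{(1R,2S)-2-[3-(benzyloxy)-4-methoxybenzyl]-1-chloro-3-[dimethyl(phenyl)silyl]propyl}-4,5-dicyclohexyl-1,3,2-dioxaborolane | COc1ccc(C[C@@H](C[Si](C)(C)c2ccccc2)[C@H](Cl)B2O[C@@H](C3CCCCC3)[C@H](C3CCCCC3)O2)cc1OCc1ccccc1
F6 | step 7 | 1-(benzyloxy)-4-(chloromethyl)-2-methoxybenzene | COc1cc(CCl)ccc1OCc1ccccc1
F7 | step 7 | [4-(benzyloxy)-3-methoxybenzyl]magnesium chloride | COc1cc(C[Mg]Cl)ccc1OCc1ccccc1
F8 | step 7 | (4S,5S)-2-{(2R,3R)-1-[4-(benzyloxy)-3-methoxyphenyl]-3-[3-(benzyloxy)-4-methoxybenzyl]-4-[dimethyl(phenyl)silyl]butan-2-yl}-4,5-dicyclohexyl-1,3,2-dioxaborolane | COc1ccc(C[C@@H](C[Si](C)(C)c2ccccc2)[C@H](B2O[C@@H](C3CCCCC3)[C@H](C3CCCCC3)O2)Cc2ccc(OCc3ccccc3)c(OC)c2)cc1OCc1ccccc1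
F9 | step 7 | (4S,5S)-2-{(2R,3R)-2-[4-(benzyloxy)-3-methoxybenzyl]-3-[3-(benzyloxy)-4-methoxybenzyl]-4-[dimethyl(phenyl)silyl]butyl}-4,5-dicyclohexyl-1,3,2-dioxaborolane | COc1ccc(C[C@@H](C[Si](C)(C)c2ccccc2)[C@H](CB2O[C@@H](C3CCCCC3)[C@H](C3CCCCC3)O2)Cc2ccc(OCc3ccccc3)c(OC)c2)cc1OCc1ccccc1
F10 | step 9 | (4R,5R)-4-[3-(benzyloxy)-4-methoxybenzyl]-5-[4-(benzyloxy)-3-methoxybenzyl]-2,2-dimethyl-1,2-oxasilinane | COc1ccc(C[C@H]2C[Si](C)(C)OC[C@@H]2Cc2ccc(OCc3ccccc3)c(OC)c2)cc1OCc1ccccc1
F11 | step 3 | {[dimethyl(phenyl)silyl]methyl}magnesium chloride | Cl[Mg]C[Si](C)(C)c1ccccc1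
F12 | step 3 | chloromagnesium {[dimethyl(phenyl)silyl]methyl}(ethenyl)(2,3-dimethylbutane-2,3-diolato)borate | Cl[Mg+].C=C[B-]1(C[Si](C)(C)c2ccccc2)OC(C)(C)C(C)(C)O1
A1 | alternative 1 | (5R)-5-{[(1R,2S,5R)-5-methyl-2-(propan-2-yl)cyclohexyl]oxy}furan-2(5H)-one | O=C1C=C[C@H](O[C@@H]2C[C@H](C)CC[C@H]2C(C)C)O1
A2 | alternative 1 | 2-[4-(benzyloxy)-3-methoxyphenyl]-1,3-dithiane | COc1cc(C2SCCCS2)ccc1OCc1ccccc1
A3 | alternative 1 | 2-(benzyloxy)-4-(bromomethyl)-1-methoxybenzene | COc1ccc(CBr)cc1OCc1ccccc1
A4 | alternative 1 | 3,4-trans-4,5-trans 3-[3-(benzyloxy)-4-methoxybenzyl]-4-{2-[4-(benzyloxy)-3-methoxyphenyl]-1,3-dithian-2-yl}-5-(menthyloxy)dihydrofuran-2(3H)-one | COc1ccc(C[C@@H](C(=O)O[C@H]2O[C@@H]3C[C@H](C)CC[C@H]3C(C)C)[C@H]2C4(c5ccc(OCc6ccccc6)c(OC)c5)SCCCS4)cc1OCc1ccccc1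
A5 | alternative 2 | (4S,5S)-4,5-dicyclohexyl-2-{(2S)-1-[4-(benzyloxy)-3-methoxyphenyl]-3-[dimethyl(phenyl)silyl]propan-2-yl}-1,3,2-dioxaborolane | COc1cc(C[C@@H](C[Si](C)(C)c2ccccc2)B2O[C@@H](C3CCCCC3)[C@H](C3CCCCC3)O2)ccc1OCc1ccccc1
A6 | alternative 2 | [3-(benzyloxy)-4-methoxybenzyl]magnesium chloride | COc1ccc(C[Mg]Cl)cc1OCc1ccccc1
A7 | alternative 2 | (4S,5S)-4,5-dicyclohexyl-2-{(2R,3R)-1-[3-(benzyloxy)-4-methoxyphenyl]-3-[4-(benzyloxy)-3-methoxybenzyl]-4-[dimethyl(phenyl)silyl]butan-2-yl}-1,3,2-dioxaborolane | COc1ccc(C[C@@H](B2O[C@@H](C3CCCCC3)[C@H](C4CCCCC4)O2)[C@H](C[Si](C)(C)c5ccccc5)Cc6ccc(OCc7ccccc7)c(OC)c6)cc1OCc1ccccc1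
A8 | alternative 3 | (E)-1-[3-(benzyloxy)-4-methoxyphenyl]-4-[4-(benzyloxy)-3-methoxyphenyl]but-2-ene | COc1ccc(C/C=C/Cc2ccc(OCc3ccccc3)c(OC)c2)cc1OCc1ccccc1
A9 | alternative 3 | dimethyl (2R,3R)-2-[3-(benzyloxy)-4-methoxybenzyl]-3-[4-(benzyloxy)-3-methoxybenzyl]butanedioate | COc1ccc(C[C@@H](C(=O)OC)[C@H](C(=O)OC)Cc2ccc(OCc3ccccc3)c(OC)c2)cc1OCc1ccccc1
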